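The west run holds twice the protic impurity of the south-west run, yet links read 22.9 % and 22.9 % at 10.0 d, so the question lies elsewhere: which feed order keeps links alive.

| flask | first end groups | second end groups | protic impurity | remark | time |
|---|---|---|---|---|---|
| west | 0.50 M | 0.475 M | 0.025 M | run made earlier |  |
| south-west | 0.50 M | 0.475 M | 0.013 M | run made earlier |  |
| south | 0.50 M | 0.475 M | 0.019 M | run made earlier |  |
| Wednesday's | 0.50 M | 0.475 M (fed, over 8.0 d) | 0.0250 M | all else is in the flask from the start; the feed brings no volume worth counting | 10 d |
| Saturday's | 0.50 M (fed, over 8.0 d) | 0.475 M | 0.0250 M | all else is in the flask from the start; the feed brings no volume worth counting | 10 d |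
| Friday's | 0.50 M | 0.475 M | 0.0250 M | everything together at the start | 10 d |

- west (time / d: links / %, first end groups / %): 0.833: 58.1, 16.6; 1.25: 53.6, 13.0; 1.67: 51.3, 13.8; 3.00: 41.9, 8.5; 4.00: 37.9, 9.4; 6.00: 32.4, 4.6; 10.0: 22.9, 4.2
- south-west (time / d: links / %, first end groups / %): 1.67: 50.9, 12.4; 3.00: 43.0, 8.6; 5.00: 33.4, 5.1; 6.00: 32.7, 4.6; 8.00: 26.1, 5.1; 10.0: 22.9, 5.1; 12.0: 20.6, 3.1
- south (time / d: links / %, first end groups / %): 1.67: 51.9, 14.2; 3.00: 44.3, 9.4; 5.00: 34.9, 5.8; 6.00: 31.3, 4.9; 8.00: 28.4, 4.5; 10.0: 23.8, 4.4; 12.0: 19.8, 2.9

(standard deviation of a reading: 1 percentage point)

- in percentages every species weighs as the first end groups in it: one side product counts as two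
- the earlier runs were read with a standard deviation of 1 percentage point
- reactions considered so far: first end groups + second end groups <-> links + released group; first end groups + protic impurity -> quenched substrate; links <-> isomer of the product; first end groups + links -> side product

* the best flask by amount of links, in percent of the first end groups charged; "all alike" if 1.5 percentage points covers them all (Wednesday's / Saturday's / Friday's / all alike)
* amount of links at the end, in percent of the first end groups charged, Wednesday's
* amount of links at the end, in percent of the first end groups charged, Saturday's
* amount of links at the end, in percent of the first end groups charged, Friday's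

The bench rule takes the charge as symmetric. With equal end groups and no other path running, c(first end groups) equals c(second end groups) and c(links) equals c(released group), so the coupling quotient Q, c(links)·c(released group) over c(first end groups)·c(second end groups), is the square of links over first end groups. The charge ratio 0.950 permits this, and the west reading at 0.833 d gives 12.3.

At 3.00 d the square reads 24.3, twice the earlier value. There the rule ends, and a balance replaces it. Counting the whole protic impurity as quenched and leaving the isomer of the product aside, the coupling extent, and hence c(released group), is 0.321 M, which gives Q = 10.3, a value from one reading that carries its scatter. The same balance puts c(second end groups) at 0.154 M and c(first end groups) at 0.0425 M, so in the west run the second end groups now stand higher.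

Slow feeds leave symmetry further behind: after 4.00 d of Saturday's feed, the first end groups fed stand to the second end groups at 0.526. The side path, taken as a bimolecular step, uses links at a rate proportional to c(first end groups)·c(links). Taking every fed group as coupled, my reckoning gives Saturday's a c(first end groups) of 0.0270 M at that moment. The same rough reckoning, with no first end groups counted as lost to the side path or the protic impurity, gives Wednesday's 0.263 M at that moment, and the symmetric rule gives Friday's 0.119 M once its coupling has run. So I expect Saturday's to keep the most links.

The forecast gave Wednesday's 22 %, Saturday's 36 % and Friday's 23 %, and named Saturday's best: “Saturday's flask keeps first end groups scarce during the feed, so links survive”.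

The flasks end at 22.8 % for Wednesday's, 38.1 % for Saturday's and 23.8 % for Friday's, with Saturday's best.

    first end groups + second end groups ⇌ links + released group (K = 10.4, k = 0.799 /M/h)
    first end groups + protic impurity → quenched substrate (k = 0.400 /M/h)
    links ⇌ isomer of the product (K = 0.448, k = 9.22 × 10⁻⁴ /h)
    first end groups + links → side product (k = 0.0664 /M/h)

In Wednesday's the coupling relaxes with a half-life of 0.153 d, short against 10 d and against the 9.69 d of links and isomer of the product. At 2.73 d in Wednesday's, the side path uses links 19 times as fast as the forward isomer step. The states of Saturday's at 10.0 d give Q = 11.0. In a neighbour of Wednesday's with 0.28 M of second end groups, the carried Q and that flask's links, released group and second end groups give first end groups of 12.0 %, and the flask holds 11.9 %.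

(The numbers in the tables were generated by integration with constants of no real substance; the scatter is artificial.)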